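**Plan**
Retrosynthesis: the benzene ring of Gentiside K is first taken back to a cyclohexane-1,2-dione carrying a phenylsulfinyl group at C4 (the source of the C4=C5 unsaturation). The ring is then cut at C1–C2 and C3–C4.
Enabling feature: the adjacent hydroxylated ring carbons C2 and C3 are an oxalyl unit. C4–C5–C6–C1, with the ester on C1, is a pentanoate chain that can be made nucleophilic at both ends (ester enolate at C1, α-sulfinyl carbanion at C4).
Forward: S-alkylation of thiophenol, esterification with tetracosan-1-ol and S-oxidation build the chain. One base-mediated double acylation with diethyl oxalate closes the only ring. Thermal loss of benzenesulfenic acid and tautomerisation then give the catechol.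
Stereochemistry: the target is achiral. The sulfur, C1 and C4 centres of the intermediates are uncontrolled and disappear on aromatisation.

Key step: step 4

Remark: the cyclic dione intermediates are drawn in their diketo forms, although they should exist largely as enols; this does not change the outcome.

**Route**

Step 1
Reactants: 1 5-bromopentanoic acid; 2 thiophenol
Product: 3 5-(phenylsulfanyl)pentanoic acid
Conditions: NaOH (2.2 equiv), EtOH/H2O, 0 °C to rt; then aq. HCl
Reagents that add atoms: none
Why: SN2 thioether formation, in which the soft thiophenolate should displace the primary bromide much faster than the carboxylate can lactonise or hydroxide can substitute.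

Step 2
Reactants: 3 5-(phenylsulfanyl)pentanoic acid; 4 tetracosan-1-ol
Product: 5 tetracosyl 5-(phenylsulfanyl)pentanoate
Conditions: DCC (1.1 equiv), DMAP (cat.), CH2Cl2, 35 °C
Reagents that add atoms: none
Why: Steglich esterification, in which the O-acylisourea/acylpyridinium should acylate the primary alcohol under neutral conditions that leave the sulfide untouched and need no excess of the long-chain alcohol.

Step 3
Reactants: 5 tetracosyl 5-(phenylsulfanyl)pentanoate
Product: 6 tetracosyl 5-(phenylsulfinyl)pentanoate (racemic at sulfur)
Conditions: mCPBA (1.0 equiv), CH2Cl2, −20 to 0 °C
Reagents that add atoms: mCPBA (3-chloroperoxybenzoic acid), OOC(=O)c1cccc(Cl)c1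
Why: Electrophilic oxidation of a sulfide by a peracid, which should stop at the sulfoxide with one equivalent because the sulfoxide is far less nucleophilic than the sulfide; the sulfur stereocentre forms racemic and is removed in step 5.

Step 4
Reactants: 6 tetracosyl 5-(phenylsulfinyl)pentanoate; 7 diethyl oxalate
Product: 10 tetracosyl 2,3-dioxo-4-(phenylsulfinyl)cyclohexane-1-carboxylate (stereoisomer/enol mixture), via dilithiated sulfinyl ester 8 (not isolated), via acyclic oxalyl adduct 9 (not isolated)
Conditions: LiN(iPr)2 (3.3 equiv), THF, −78 °C, slow addition of 6; then (CO2Et)2 (1.3 equiv), −78 to 0 °C; cold 1 M HCl quench; concentrate below 30 °C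
Reagents that add atoms: none
Why: Proposed new method: the closest known reaction type is the Claisen–Dieckmann annulation of dialkyl adipates with dialkyl oxalates, extended here to a chain whose second terminus is activated by a sulfinyl group instead of an ester, and the two separate events (C-acylation of an α-sulfinyl carbanion by an ester, crossed Claisen condensation of an ester enolate with an oxalate) are each well known. The ester α-CH is the more acidic site, so the first equivalent of base should mask the tetracosyl ester as its enolate before the second generates the α-sulfinyl carbanion to give dianion 8; the more basic carbanion at C4 should then add to diethyl oxalate and lose ethoxide to form C3–C4 in 9, and the C1 ester enolate, regenerated by the excess base if the newly acidic C4–H quenches it, should attack the remaining ethyl ester carbonyl to form C1–C2. This ring closure is a 6-exo-trig Dieckmann condensation enforced by the four-carbon spacing between the two nucleophilic carbons, and the same ring results if the ester enolate acylates first. Deprotonation of the product to a doubly stabilised enolate should make both condensations irreversible. No stereocentre of the target is created, and C1, C4 and sulfur in 10 are uncontrolled and are all erased in step 5. The step needs C4 to acylate oxalate and not the molecule's own ester (5-exo closure to a 2-sulfinylcyclopentanone), and needs the tetracosyl ester to survive LiOEt; both are secured by keeping that ester as an enolate throughout, first of the pentanoate and then of the β-keto ester.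

Step 5
Reactants: 10 tetracosyl 2,3-dioxo-4-(phenylsulfinyl)cyclohexane-1-carboxylate
Product: 12 Gentiside K (tetracosyl 2,3-dihydroxybenzoate), via ene-dione 11 (not isolated)
Conditions: degassed PhMe, 80–90 °C, Ar
Reagents that add atoms: none
Why: Sulfoxide pyrolysis (Ei syn-elimination of an α-sulfinyl ketone) can only engage the C5 hydrogens, and the resulting ene-dione 11 is a keto tautomer of the catechol that should aromatise by proton shifts, leaving no stereocentre.

**Compound list**

1 | 5-bromopentanoic acid | OC(=O)CCCCBr | starting material
2 | thiophenol | Sc1ccccc1 | starting material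
3 | 5-(phenylsulfanyl)pentanoic acid | OC(=O)CCCCSc1ccccc1 | intermediate
4 | tetracosan-1-ol | CCCCCCCCCCCCCCCCCCCCCCCCO | starting material
5 | tetracosyl 5-(phenylsulfanyl)pentanoate | CCCCCCCCCCCCCCCCCCCCCCCCOC(=O)CCCCSc1ccccc1 | intermediate
6 | tetracosyl 5-(phenylsulfinyl)pentanoate (racemic at sulfur) | CCCCCCCCCCCCCCCCCCCCCCCCOC(=O)CCCCS(=O)c1ccccc1 | intermediate
7 | diethyl oxalate | CCOC(=O)C(=O)OCC | starting material
8 | dilithium dianion of 6: ester enolate at C1, α-sulfinyl carbanion at C4 (not isolated) | [Li+].[Li+].CCCCCCCCCCCCCCCCCCCCCCCCOC([O-])=CCC[CH-]S(=O)c1ccccc1 | intermediate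
9 | 1-ethyl 7-tetracosyl 2-oxo-3-(phenylsulfinyl)heptanedioate, present as its lithium enolate and drawn neutral (not isolated) | CCCCCCCCCCCCCCCCCCCCCCCCOC(=O)CCCC(S(=O)c1ccccc1)C(=O)C(=O)OCC | intermediate
10 | tetracosyl 2,3-dioxo-4-(phenylsulfinyl)cyclohexane-1-carboxylate (stereoisomer/enol mixture) | CCCCCCCCCCCCCCCCCCCCCCCCOC(=O)C1CCC(S(=O)c2ccccc2)C(=O)C1=O | intermediate
11 | tetracosyl 2,3-dioxocyclohex-4-ene-1-carboxylate, drawn as the dione (not isolated) | CCCCCCCCCCCCCCCCCCCCCCCCOC(=O)C1CC=CC(=O)C1=O | intermediate
12 | Gentiside K (tetracosyl 2,3-dihydroxybenzoate) | CCCCCCCCCCCCCCCCCCCCCCCCOC(=O)c1cccc(O)c1O | target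

**Step count**
Total steps: 5. Longest linear sequence: 5 steps (1 → 3 → 5 → 6 → 10 → 12).

**Steps most likely to fail**

Step 4 (the step carrying the proposed new method). The second, sulfinyl deprotonation may be incomplete, or proton exchange with the acidic first acylation product may quench the remaining carbanion. The material would then stop at open-chain stages, close in the 5-exo mode onto its own ester, or undergo ester exchange with LiOEt. The fallback sets out from 5 and comes back at 10, and separates the two acylations so that only one kind of carbanion is present at a time. Sulfide ester 5 is converted into its ester enolate with LiN(iPr)2 (2.1 equiv, THF, −78 °C) and condensed with 7 in a crossed Claisen reaction. This gives 1-ethyl 4-tetracosyl 2-oxo-3-[3-(phenylsulfanyl)propyl]butanedioate F1, in which C1–C2 is already in place. Oxidation with mCPBA (1.0 equiv, CH2Cl2, −78 °C) should give 1-ethyl 4-tetracosyl 2-oxo-3-[3-(phenylsulfinyl)propyl]butanedioate F2. Treatment of F2 with LiN(iPr)2 (3 equiv, THF, −78 to 0 °C) should form the β-keto ester enolate first and the α-sulfinyl carbanion second. That carbanion acylates intramolecularly on the ethyl ester (6-exo-trig) and forms C3–C4 to give 10. All three operations are known reaction types: crossed Claisen condensation with an oxalate, sulfide oxidation, and intramolecular acylation of a sulfinyl carbanion by an ester.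

Step 5. The benzenesulfenic acid released, or the thiosulfinate it forms by self-condensation, may be recaptured by the enol or by the electron-rich catechol. The sulfoxide may also rest on an enolised, sp2 C4 from which syn-elimination is impossible. The fallback sets out from 10 and comes back at 12, and replaces the elimination by reductive removal of sulfur followed by dehydrogenation. Aluminium amalgam Al(Hg) in THF/H2O at 0 °C should cleave the activated C–S bond of the α-sulfinyl ketone to give tetracosyl 2,3-dioxocyclohexane-1-carboxylate F3. Iodine-catalysed dehydrogenative aromatisation of F3 (I2 cat., DMSO as terminal oxidant, 80 °C) should then give 12.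

Step 3. Oxidation may run on to the sulfone, or stay incomplete because the waxy ester dissolves poorly at low temperature. The fallback sets out from 3 and comes back at 6, and moves the oxidation to the water-compatible acid stage. NaIO4 (1.05 equiv, MeOH/H2O, 0 °C) should oxidise 3 cleanly to 5-(phenylsulfinyl)pentanoic acid F4, with no over-oxidation. Mitsunobu esterification of F4 with 4 (PPh3, DIAD, THF, 0 °C to rt) should give 6 under neutral conditions that avoid sulfoxide activation by acyl chlorides or strong acid.

**Further compounds**

F1 | step 4 | 1-ethyl 4-tetracosyl 2-oxo-3-[3-(phenylsulfanyl)propyl]butanedioate | CCCCCCCCCCCCCCCCCCCCCCCCOC(=O)C(CCCSc1ccccc1)C(=O)C(=O)OCC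
F2 | step 4 | 1-ethyl 4-tetracosyl 2-oxo-3-[3-(phenylsulfinyl)propyl]butanedioate | CCCCCCCCCCCCCCCCCCCCCCCCOC(=O)C(CCCS(=O)c1ccccc1)C(=O)C(=O)OCC
F3 | step 5 | tetracosyl 2,3-dioxocyclohexane-1-carboxylate | CCCCCCCCCCCCCCCCCCCCCCCCOC(=O)C1CCCC(=O)C1=O
F4 | step 3 | 5-(phenylsulfinyl)pentanoic acid | OC(=O)CCCCS(=O)c1ccccc1
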